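All runs were computed for an exercise; the scatter is artificial.

Early times give the share of left-handed product nothing to stand on: up to 8.00 h in the beta run and 12.0 h in the epsilon run every product reading is at most 2%, less than two scatters of 1.5 percentage points, so these readings cannot be told from zero and weigh nothing in the reckoning here. The later readings carry it, at 15.0 h and 25.0 h in the beta run and at 20.0 h and 25.0 h in the epsilon run, which sum to 36.0% left-handed and 18.0% right-handed.

| setting | beta | epsilon | flask |
|---|---|---|---|
| left-handed substrate | 21 mM | 33 mM | 15 mM |
| right-handed substrate | 21 mM | 33 mM | 15 mM |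
| partner | 30 mM | 30 mM | 30.0 mM |
| protic impurity | 1.5 mM | 1.5 mM | 1.50 mM |
| precatalyst | 7.5 µM | 7.5 µM | 7.5 µM |
| remark | run made earlier | run made earlier |  |
| time |  |  | 20 h |

| run | time / h | left-handed product / % | right-handed product / % | left-handed substrate / % |
|---|---|---|---|---|
| beta | 2.00 | 1 | 2 | 50 |
| beta | 3.00 | 0 | 0 | 50 |
| beta | 5.00 | 0 | 0 | 48 |
| beta | 8.00 | 2 | 2 | 48 |
| beta | 15.0 | 9 | 6 | 43 |
| beta | 25.0 | 15 | 3 | 38 |
| epsilon | 1.50 | 1 | 0 | 50 |
| epsilon | 5.00 | 0 | 1 | 50 |
| epsilon | 8.00 | 0 | 0 | 48 |
| epsilon | 12.0 | 0 | 1 | 46 |
| epsilon | 20.0 | 6 | 4 | 43 |
| epsilon | 25.0 | 6 | 5 | 40 |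

(readings scatter by 1.5 percentage points)

* excess of left-handed product over right-handed product in the product at 1.0 h
* excess of left-handed product over right-handed product in the product at 20 h
* part of the left-handed substrate and right-handed substrate charged together that has reacted at 20 h

- free catalyst is single-handed; left-handed substrate and right-handed substrate are mirror images of each other, charged as a racemate, each of them at the stated concentration
- the analysis behind the earlier runs scatters by 1.5 percentage points, standard deviation
- steps that have been proposed: free catalyst + left-handed substrate <-> catalyst intermediate A; free catalyst + right-handed substrate <-> catalyst intermediate B; partner + catalyst intermediate A -> free catalyst + left-handed product; partner + catalyst intermediate B -> free catalyst + right-handed product; partner + precatalyst -> free catalyst + spent reagent; partner + protic impurity -> quenched reagent; partner <-> dormant form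
- an excess is below zero if the other one leads

From a racemate, equal rates put c(left-handed product)/(c(left-handed product)+c(right-handed product)) at 0.5, and the excess (enantiomeric excess) is the distance from that zero, doubled. One scatter on a single left-handed late reading moves this share by 0.93 points, but on a right-handed one by 1.9 points, twice as far, so the small right-handed readings have to be known best. All eight together leave the share uncertain by 4.1 points. Pooled over the late readings of the beta and epsilon runs, the share reads 66.7%, and this left share of the product goes forward; my own reckoning for the flask is therefore an excess of 33.3%, give or take 8.2 points, at both asked times.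

The forecast gives 32% at 1.0 h, 32% at 20 h and 20% reacted, holding that “The selectivity ratio should not depend on catalyst level”.

The flask gives 26.2% at 1.0 h, 39.1% at 20 h and 16.7% reacted, its excess standing at 36.0% at 10.0 h on the way up. The flask's left share at 20 h is 69.5%, less than one uncertainty above the 66.7% read from the earlier runs, and that read share, applied to the 16.7% reacted, gives 11.1% left-handed product, where the flask holds 11.6%.

    free catalyst + left-handed substrate ⇌ catalyst intermediate A (K = 240 M⁻¹, k = 27000 M⁻¹ h⁻¹)
    free catalyst + right-handed substrate ⇌ catalyst intermediate B (K = 38.0 M⁻¹, k = 2.10 × 10⁵ M⁻¹ h⁻¹)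
    partner + catalyst intermediate A → free catalyst + left-handed product (k = 34000 M⁻¹ h⁻¹)
    partner + catalyst intermediate B → free catalyst + right-handed product (k = 14000 M⁻¹ h⁻¹)
    partner + precatalyst → free catalyst + spent reagent (k = 0.780 M⁻¹ h⁻¹)
    partner + protic impurity → quenched reagent (k = 7.90 M⁻¹ h⁻¹)
    partner ⇌ dormant form (K = 0.480, k = 0.0740 h⁻¹)

In the neighbouring flask with 0.0030 mM of precatalyst, 7.33% has reacted at 20 h, so the carried share gives 4.89% left-handed product; the computed amount in that flask is 5.09%, at an excess of 38.8%.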